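**Flat curve.** A flat curve tempts one to call the reagent spent, yet the balance of the midnight flask says otherwise. Reagent is the limiting reagent, charged at 6.00 mM against 10 mM of starting material. The readings from 15.0 h on average 47.7 %, so if each target takes one reagent, 1.23 mM of reagent stays free.

| setting | midnight | dawn | flask |
|---|---|---|---|
| starting material | 10 mM | 10 mM | 10 mM |
| reagent | 6 mM | 3 mM | 6.00 mM |
| capture agent | 3 mM | 3 mM | 3.00 mM |
| free catalyst | 1 mM | 1 mM | 1.0 mM |
| temperature | 25 °C | 31 °C | 25 °C |
| remark | the very flask that is asked about, followed so far | run made earlier |  |
| time |  |  | 40 h |

| run | time / h | target / % |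
|---|---|---|
| midnight | 1.33 | 18.1 |
| midnight | 4.00 | 39.0 |
| midnight | 6.00 | 42.9 |
| midnight | 10.0 | 45.6 |
| midnight | 15.0 | 48.9 |
| midnight | 20.0 | 46.6 |
| midnight | 25.0 | 47.7 |
| dawn | 0.167 | 2.7 |
| dawn | 0.500 | 11.2 |
| dawn | 0.833 | 14.1 |
| dawn | 1.33 | 20.1 |
| dawn | 2.00 | 23.0 |
| dawn | 2.50 | 23.3 |
| dawn | 3.00 | 25.5 |

(readings scatter by 1 percentage point)

- teal: change nothing and wait 40 h more
- amber: at 40 h take out 90 % of the target then present, then wait 40 h
- grey: at 40 h raise the temperature by 20 K, then wait 40 h
- green: at 40 h add free catalyst, 100 % of the amount charged, then wait 40 h
- blue: at 40 h add reagent, 100 % of the amount charged, then wait 40 h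

- target, in percent of the starting material first charged, at 40 h
- the remedy with the largest gain of target, or "none" below 2 percentage points (teal / amber / grey / green / blue / none)
- target present, with what was taken out counted in, in percent of the starting material first charged, after amber
- target present, with what was taken out counted in, in percent of the starting material first charged, after grey

- what is taken out of target is counted as made
- additions bring no volume worth counting

**Upper bound.** The reagent balance caps target in this flask at 60.0 %. The readings press harder: target rose by 21 percentage points between 1.33 h and 4.00 h, but changed by −1.2 points between 15.0 h and 25.0 h. So, as an estimate for 40 h, the upper edge comes down to the highest late reading, 48.9 %.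

**Lower bound.** The late readings show no steady fall, so the lowest of them, 46.6 %, stands as the lower edge of the estimate.

**A reckoning.** With starting material and reagent both present, this reckoning reads the stop as the catalyst's. The turnover yield, target made per catalyst charged (the turnover number), reads 4.77. At that yield, green's fresh catalyst could carry 4.77 mM, more than the reagent left. So the reckoning names green, with a gain up to the ceiling of 12 points.

**The forecast.** It gives 47.3 %, inside the bracket, then blue as remedy, 54 % after amber and 46 % after grey: “The smooth approach to a level fits a reversible reaction”. On the remedy it parts from the reckoning above.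

**The result.** The flask gives 47.5 %, also inside the bracket. The best remedy is green, gaining 12 points, while blue gains 0 points. Amber gives 47.5 % and grey 47.5 %.

    starting material + free catalyst → catalyst intermediate A (k = 20.2 /M/min, Ea = 51.0 kJ/mol)
    catalyst intermediate A → catalyst intermediate B (k = 0.176 /min, Ea = 83.0 kJ/mol)
    reagent + catalyst intermediate B ⇌ catalyst intermediate C (K = 140 /M, k = 129 /M/min, Ea = 35.0 kJ/mol, ΔH = 2.00 kJ/mol)
    catalyst intermediate C → by-product + catalyst intermediate D (k = 0.247 /min, Ea = 95.0 kJ/mol)
    catalyst intermediate D → free catalyst + target (k = 0.167 /min, Ea = 90.0 kJ/mol)
    capture agent + catalyst intermediate B → trapped intermediate (k = 6.97 /M/min, Ea = 52.0 kJ/mol)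
    (constants at 25 °C)

**The stop.** Capture of catalyst intermediate B by capture agent is a part of the stop: the run without that step reaches 60.0 % against 47.5 %, and green's gain there falls to 0 points. After 40.0 h the trapped intermediate holds >99.9 % of the catalyst, so the 4.77 read off the midnight run is the target per catalyst, on average, before capture.

**Second flask.** The neighbour charged with 2.5 mM of free catalyst has a yield worth 11.9 mM, more than its 6.00 mM of reagent, so the reckoning expects the reagent ceiling of 60.0 % there. The computed neighbour gives 59.9 %, with 0.12 % of its reagent left.

The data were generated by integration with made-up constants, and the scatter is random.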